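Target cannot pass the substrate charged, so a percentage cannot grow in step with time. I therefore reckoned in powers of ten of the part of the charge not yet read as target.

| flask | substrate | reagent | remark | time |
|---|---|---|---|---|
| teal | 0.80 M | 3 M | run made earlier |  |
| blue | 1.5 M | 3 M | run made earlier |  |
| red | 2 M | 2.3 M | run made earlier |  |
| beta | 1.2 M | 2.00 M |  | 3.0 h |
| theta | 2.0 M | 3.00 M |  | 6.0 h |

| run | time / h | target / % |
|---|---|---|
| teal | 0.200 | 2.5 |
| teal | 0.667 | 8.1 |
| teal | 1.00 | 15.1 |
| teal | 1.50 | 17.9 |
| teal | 2.50 | 25.4 |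
| teal | 3.00 | 30.7 |
| blue | 0.250 | 0.9 |
| blue | 0.417 | 3.5 |
| blue | 0.667 | 7.2 |
| blue | 1.00 | 11.0 |
| blue | 2.00 | 23.6 |
| blue | 3.00 | 29.1 |
| red | 0.667 | 7.6 |
| red | 1.33 | 11.0 |
| red | 2.00 | 15.6 |
| red | 2.50 | 18.4 |
| red | 3.00 | 21.8 |

(standard deviation of a reading: 1 percentage point)

1. which one finishes higher in amount of target, in percent of the substrate charged ("neither" within 2 percentage points) (beta / theta / neither)
2. amount of target at the end, in percent of the substrate charged, beta
3. amount of target at the end, in percent of the substrate charged, theta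

- the earlier runs were read with a standard deviation of 1 percentage point
- a reading or a percentage of target counts all its forms, free or not

I began with teal. Its last reading left 69.3% of the charge not yet target, which is 0.159 powers of ten. I divided that by mean reagent times time. For the mean I took the start and end of each run, with one reagent spent per target. Teal gave 5.13 × 10⁻⁶ M⁻¹ s⁻¹ and red gave 4.75 × 10⁻⁶ M⁻¹ s⁻¹, less than teal. Their middle, put into the integrated second-order law, gave 45.5% for theta.

The weak link was the one reagent per target. Red had spent a larger share of its reagent than teal or blue, and it read lower than both. I tried two, an apparent stoichiometry. Teal, blue and red then gave 5.35 × 10⁻⁶ M⁻¹ s⁻¹, 5.39 × 10⁻⁶ M⁻¹ s⁻¹ and 5.30 × 10⁻⁶ M⁻¹ s⁻¹, a smaller gap. With this scatter that was a judgement, not a proof. Their mean, D = 5.35 × 10⁻⁶ M⁻¹ s⁻¹, is the decade rate: powers of ten of the charge not yet target lost per molar second of reagent.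

With charges a of substrate and b of reagent, I set r = 10^(Dt(b − 2a)), and the fraction read as target is b(1 − r)/(2a − rb). Beta came to 20.6% and theta to 41.2%.

The forecast named theta, with 20.5% for beta and 45% for theta, and noted: “Theta is a long extrapolation”.

The flask gave 21.1% for beta and 40.0% for theta, so theta finished higher.

    substrate ⇌ intermediate A (K = 0.660, k = 0.00370 s⁻¹)
    reagent + intermediate A → target (k = 3.50 × 10⁻⁵ M⁻¹ s⁻¹)
    substrate → intermediate B (k = 2.10 × 10⁻⁵ s⁻¹)
    reagent + intermediate B → intermediate C (k = 1.80 × 10⁻⁵ M⁻¹ s⁻¹)
    reagent + intermediate C ⇌ intermediate D (K = 0.260 M⁻¹, k = 4.20 × 10⁻⁵ M⁻¹ s⁻¹)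
    intermediate B → side product (k = 1.00 × 10⁻⁴ s⁻¹)
    reagent + target ⇌ idle adduct, settled at all times (K = 2.60 M⁻¹)
    reagent + target → over-reaction product (k = 4.30 × 10⁻⁶ M⁻¹ s⁻¹)

At 6.00 h theta had spent about twice as much reagent as the target read, and idle adduct stood at 31.6% of the charge. D, through its theta figure, put reagent left at 45.1% of its charge, and the flask held 49%.

For a neighbour flask, theta with 0.75 M of reagent, D gave 11.8%. The computed flask gave 12.4%.

The earlier runs and the new flask were generated by integration with constants of no real substance, noise included.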